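The route rests on disconnecting the C4–C5 bond of ring A. Ring B of the target, with the C8 and C10 methyls, C11 and the C7 oxygen, is the methyl-substituted dienone ring of (−)-α-santonin. Santonin's quaternary carbon already has the C10 configuration. Its second ring and propionate arm supply C1–C4 and both C4 methyl carbons. Oxidative scission of that second ring gives precursor 7, a 4,4-disubstituted cyclohexadienone (C9 ester, C8 methyl) carrying a CH2CH2C(O)CH(Me)CO2Me chain on C10. One base-catalysed intramolecular Michael addition of C4 to C5, the only unsubstituted enone β-carbon, closes ring A and completes the fifteen-carbon drimane skeleton. All later stereocentres are set from the α face.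

Key step: step 5

Assumption: eudesmane numbering is used for 1–6 and labdane numbering from 7 on; C4 (7–22), C7 (6, 14) and C8 (16–19) are carried as epimer mixtures and drawn without descriptor, because each of these centres is erased or reset later.

Step 1
Reactants: 1 (−)-α-santonin
Product: 3 methyl santoninate [methyl (11S)-6α-hydroxy-3-oxoeudesma-1,4-dien-12-oate], via sodium santoninate 2 (not isolated)
Conditions: NaOH (1.05 equiv), EtOH/H2O, 40 °C, dark; evaporate; MeI, DMF, rt
Reagents that add atoms: sodium hydroxide [Na+].[OH-]; iodomethane CI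
Why: Saponification of the γ-lactone and SN2 O-alkylation of the carboxylate in the same flask keep the medium non-acidic, so the hydroxy acid should be trapped as its ester before it can relactonise, and no stereocentre is touched.

Step 2
Reactants: 3 methyl santoninate (used crude)
Product: 4 methyl (11S)-3,6-dioxoeudesma-1,4-dien-12-oate
Conditions: DMP, NaHCO3, CH2Cl2, 0 °C → rt
Reagents that add atoms: none
Why: Buffered Dess–Martin oxidation should convert the secondary allylic C6 carbinol into the ketone under neutral conditions that neither relactonise 3 nor disturb the dienone.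

Step 3
Reactants: 4 methyl (11S)-3,6-dioxoeudesma-1,4-dien-12-oate
Product: 6 methyl 7-hydroxy-3,6-dioxoeudesma-1,4-dien-12-oate (C7 either configuration), via potassium enolate 5 (not isolated)
Conditions: KHMDS (1.1 equiv), THF, −78 °C; 2-(phenylsulfonyl)-3-phenyloxaziridine, −78 °C; AcOH quench
Reagents that add atoms: 2-(phenylsulfonyl)-3-phenyloxaziridine O=S(=O)(c1ccccc1)N1OC1c1ccccc1; KHMDS C[Si](C)(C)[N-][Si](C)(C)C.[K+] (K+ of 5 only)
Why: Kinetic α′-deprotonation of the C6 ketone removes the axial, α-face C7–H faster than the vinylogous C4-methyl protons or the ester α-proton, and Davis-type enolate hydroxylation then places oxygen on C7, whose configuration is irrelevant because the centre becomes a ketone in step 4.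

Step 4
Reactants: 6 methyl 7-hydroxy-3,6-dioxoeudesma-1,4-dien-12-oate
Product: 7 seco-santonin keto diester [methyl (S)-6-(5-methoxy-4-methyl-3,5-dioxopentyl)-2,6-dimethyl-3-oxocyclohexa-1,4-diene-1-carboxylate]
Conditions: Pb(OAc)4, MeOH/toluene 1:1, 0 °C
Reagents that add atoms: methanol CO
Why: Criegee-type lead tetraacetate cleavage of the α-ketol through its methyl hemiketal breaks the old C6–C7 bond and should deliver the ring ester and the side-chain ketone in one operation, C10 being untouched and C4 being a freely epimerising β-keto ester carbon.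

Step 5
Reactants: 7 seco-santonin keto diester
Product: 8 dimethyl 3,7-dioxo-5β-drim-8-ene-11,19-dioate (cis-fused: 5β-H and 10β-Me; C4 either epimer)
Conditions: Cs2CO3 (0.2 equiv), MeCN, 0 °C → rt
Reagents that add atoms: none
Why: Catalytic carbonate deprotonates only the β-keto ester C4–H, by far the most acidic site, and the delocalised enolate adds through C4 to C5, the β-carbon of the C5=C6–C7=O enone; the C6–C7 enolate so formed is protonated by a further molecule of 7, which regenerates the donor, so the flask never holds a full equivalent of base and the retro-addition stays slow. The closest known reaction type is the intramolecular Michael addition of a tethered 1,3-dicarbonyl to a 4,4-disubstituted cyclohexa-2,5-dienone. Ring A (C10–C1–C2–C3–C4–C5) closes in a 6-(enolendo)-exo-trig mode. C5 is controlled by C10, because the short tether leaves C10 on the α face and can reach C5 only from that face, so H5 ends β and the decalin is cis-fused, whereas C4 forms under no useful control. Neither new centre has to last, since C5 returns to sp2 in step 6 and C4 becomes CMe2 in step 16. The step needs site selectivity between the two enone β-carbons, and the substrate secures it: C9 carries the ester and attack there would create three contiguous quaternary carbons, whereas C5 is a CH.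

Step 6
Reactants: 8 dimethyl 3,7-dioxo-5β-drim-8-ene-11,19-dioate
Product: 9 dimethyl 3,7-dioxodrima-5,8-diene-11,19-dioate
Conditions: DDQ (1.5 equiv), TsOH·H2O (cat.), 1,4-dioxane, reflux
Reagents that add atoms: none
Why: DDQ dehydrogenation of a cyclohex-2-enone to the cross-conjugated dienone proceeds through the C6=C7 dienol (the only one this enone can form) and hydride loss from C5, leaves the saturated C3 ketone alone as with steroidal enone/saturated-ketone pairs, avoids the strong base that would trigger retro-addition, and erases the cis C5 centre.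

Step 7
Reactants: 9 dimethyl 3,7-dioxodrima-5,8-diene-11,19-dioate
Product: 11 dimethyl 7-oxo-3-(trifluoromethylsulfonyloxy)drima-2,5,8-triene-11,19-dioate, via potassium enolate 10 (not isolated)
Conditions: KHMDS (1.1 equiv), THF, −78 °C; PhNTf2, −78 → 0 °C
Reagents that add atoms: N-phenylbis(trifluoromethanesulfonimide) O=S(=O)(N(c1ccccc1)S(=O)(=O)C(F)(F)F)C(F)(F)F; KHMDS C[Si](C)(C)[N-][Si](C)(C)C.[K+] (K+ of 10 only)
Why: In 9 only C2–H is α to a ketone, so kinetic enolisation with a non-nucleophilic base (no retro-Claisen at the crowded C3/C4 unit) followed by O-sulfonylation should give the Δ2 enol triflate.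

Step 8
Reactants: 11 enol triflate
Product: 12 dimethyl 7-oxodrima-2,5,8-triene-11,19-dioate
Conditions: Pd(OAc)2 (5 mol %), PPh3 (10 mol %), HCO2H, Et3N, DMF, 60 °C
Reagents that add atoms: none
Why: Palladium-catalysed formate reduction of an enol triflate (oxidative addition, formate decarboxylation, reductive elimination) replaces C3–O by C3–H and tolerates enones and esters.

Step 9
Reactants: 12 dimethyl 7-oxodrima-2,5,8-triene-11,19-dioate
Product: 13 dimethyl 7-oxodrima-5,8-diene-11,19-dioate
Conditions: H2 (1 atm), RhCl(PPh3)3 (10 mol %), toluene/EtOH, rt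
Reagents that add atoms: none
Why: Homogeneous hydrogenation with RhCl(PPh3)3 discriminates by substitution, so the cis-disubstituted Δ2 alkene should be saturated while the tri- and tetrasubstituted dienone alkenes stay, which completes the deletion of the C3 ketone.

Step 10
Reactants: 13 dimethyl 7-oxodrima-5,8-diene-11,19-dioate
Product: 14 drima-5,8-diene-7,11,19-triol (C7 either configuration)
Conditions: DIBAL-H (7 equiv), CH2Cl2, −78 → 0 °C; Rochelle salt
Reagents that add atoms: none
Why: Exhaustive DIBAL-H reduction takes both esters to primary alcohols and the dienone 1,2 to the bis-allylic carbinol, whose configuration does not matter since it is re-oxidised next.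

Step 11
Reactants: 14 drima-5,8-diene-7,11,19-triol
Product: 15 19-hydroxy-7-oxodrima-5,8-dien-11-al
Conditions: activated MnO2 (excess), CH2Cl2, rt
Reagents that add atoms: none
Why: Manganese dioxide oxidises only allylic alcohols, so C7 and C11 return to the carbonyl level while the neopentyl C19 alcohol stays, which tells the two former ester carbons apart without a protecting group.

Step 12
Reactants: 15 19-hydroxy-7-oxodrima-5,8-dien-11-al
Product: 16 19-hydroxy-7-oxodrim-5-en-11-al (9α-H and 9β-CHO; C8 mixture)
Conditions: Zn dust, AcOH/THF, 0 °C → rt, short contact; used at once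
Reagents that add atoms: none
Why: Zinc–acetic acid reduction of the 2-ene-1,4-dicarbonyl unit (far easier to reduce than the simple Δ5 enone) saturates C8–C9, and kinetic protonation of the C9=C11 enol from the α face, opposite the axial C10 methyl, should set 9α-H, C8 being left as a mixture that step 15 resets.

Step 13
Reactants: 16 19-hydroxy-7-oxodrim-5-en-11-al; 17 methyltriphenylphosphonium bromide
Product: 18 19-hydroxy-13,14,15,16-tetranorlabda-5,11-dien-7-one (9α-H)
Conditions: 17 (2.3 equiv), KHMDS (2.2 equiv), THF, 0 °C; then 16, −78 → 0 °C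
Reagents that add atoms: 17 methyltriphenylphosphonium bromide C[P+](c1ccccc1)(c1ccccc1)c1ccccc1.[Br-]
Why: Wittig methylenation at low temperature is much faster at the aldehyde than at the hindered conjugated ketone (one equivalent of ylide is spent on the free alcohol) and removes the carbonyl that makes C9–H acidic, so C9 is locked.

Step 14
Reactants: 18 19-hydroxy-13,14,15,16-tetranorlabda-5,11-dien-7-one
Product: 19 19-tosyloxy-13,14,15,16-tetranorlabda-5,11-dien-7-one
Conditions: TsCl, DMAP, pyridine, CH2Cl2, rt
Reagents that add atoms: p-toluenesulfonyl chloride Cc1ccc(cc1)S(=O)(=O)Cl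
Why: Sulfonylation of the only hydroxyl group gives a neopentyl tosylate that is inert to substitution and elimination in the next step and, unlike a mesylate, has no acidic α-protons.

Step 15
Reactants: 19 19-tosyloxy-13,14,15,16-tetranorlabda-5,11-dien-7-one
Product: 21 8α-hydroxy-19-tosyloxy-13,14,15,16-tetranorlabda-5,11-dien-7-one (8β-Me), via potassium dienolate 20 (not isolated)
Conditions: KHMDS (1.1 equiv), THF, −78 → −40 °C; 2-(phenylsulfonyl)-3-phenyloxaziridine, −78 °C; AcOH quench
Reagents that add atoms: 2-(phenylsulfonyl)-3-phenyloxaziridine O=S(=O)(c1ccccc1)N1OC1c1ccccc1; KHMDS C[Si](C)(C)[N-][Si](C)(C)C.[K+] (K+ of 20 only)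
Why: C6 is vinylic and C4/C10 are quaternary, so the Δ5 alkene acts as a blocking group and base can only form the C7=C8 dienolate, which in a Davis-type hydroxylation is attacked from the α face, anti to the C10 methyl and the 9β-vinyl group, giving 8α-OH/8β-Me.

Step 16
Reactants: 21 8α-hydroxy-19-tosyloxy-13,14,15,16-tetranorlabda-5,11-dien-7-one
Product: 23 13,14,15,16-tetranorlabda-5,11-diene-7β,8α-diol, via 7β-ol tosylate 22 (not isolated)
Conditions: LiEt3BH (6 equiv), THF, −78 °C, then 65 °C
Reagents that add atoms: none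
Why: Lithium triethylborohydride first adds 1,2 to the enone from the α face (the β face is closed by the axial 8β- and 10β-methyls, and C5 is too hindered for 1,4-attack) to set 7β-OH, and on heating displaces the neopentyl tosylate in an SN2 hydride reduction, so C19 becomes methyl and C4 ceases to be a stereocentre.

Step 17
Reactants: 23 13,14,15,16-tetranorlabda-5,11-diene-7β,8α-diol
Product: 24 7β,8α-bis(triethylsilyloxy)-13,14,15,16-tetranorlabda-5,11-diene
Conditions: TESOTf (3 equiv), 2,6-lutidine, CH2Cl2, −78 → 0 °C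
Reagents that add atoms: triethylsilyl trifluoromethanesulfonate CC[Si](CC)(CC)OS(=O)(=O)C(F)(F)F
Why: A silyl triflate with a hindered pyridine silylates the secondary allylic as well as the tertiary hydroxyl, which masks O7 for the later selective acetylation of O6 and stops O8 from forming a lactol with C12.

Step 18
Reactants: 24 7β,8α-bis(triethylsilyloxy)-13,14,15,16-tetranorlabda-5,11-diene
Product: 26 7β,8α-bis(triethylsilyloxy)-13,14,15,16-tetranorlabdane-6α,12-diol (5α-H), via bis-alkylborane 25 (not isolated)
Conditions: BH3·THF (6 equiv), THF, 0 → 40 °C; then 3 M NaOH, 30% H2O2, 0 °C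
Reagents that add atoms: hydrogen peroxide OO; borane B (boron of 25 only)
Why: Hydroboration–oxidation: borane adds anti-Markovnikov to the vinyl group (boron on C12) and syn to Δ5 with boron on the less substituted C6 from the α face, opposite the axial C4β/C10 methyls and trans to 7β-OSiEt3, and oxidation with retention gives 5α-H (trans-decalin) and 6α-OH.

Step 19
Reactants: 26 7β,8α-bis(triethylsilyloxy)-13,14,15,16-tetranorlabdane-6α,12-diol
Product: 27 6α-hydroxy-7β,8α-bis(triethylsilyloxy)-13,14,15,16-tetranorlabdan-12-al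
Conditions: TEMPO (10 mol %), PhI(OAc)2 (1.1 equiv), CH2Cl2, rt
Reagents that add atoms: none
Why: Oxoammonium (TEMPO) oxidation is sterically selective for the unhindered primary C12 alcohol and should stop at the aldehyde, leaving the crowded equatorial 6α-OH.

Step 20
Reactants: 27 6α-hydroxy-7β,8α-bis(triethylsilyloxy)-13,14,15,16-tetranorlabdan-12-al
Product: 28 6α-acetoxy-7β,8α-bis(triethylsilyloxy)-13,14,15,16-tetranorlabdan-12-al
Conditions: Ac2O, DMAP, pyridine, rt → 40 °C
Reagents that add atoms: acetic anhydride CC(=O)OC(C)=O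
Why: DMAP-catalysed acylation esterifies the only free hydroxyl under weakly basic conditions that do not enolise the aldehyde or move the silyl groups.

Step 21
Reactants: 28 6α-acetoxy-7β,8α-bis(triethylsilyloxy)-13,14,15,16-tetranorlabdan-12-al; 29 ethyltriphenylphosphonium bromide
Product: 30 (12Z)-6α-acetoxy-13-iodo-7β,8α-bis(triethylsilyloxy)-14,15-dinorlabd-12-ene
Conditions: 29, n-BuLi, THF, rt; I2, −78 °C; NaHMDS, −20 °C; then 28, −78 °C
Reagents that add atoms: 29 ethyltriphenylphosphonium bromide CC[P+](c1ccccc1)(c1ccccc1)c1ccccc1.[Br-]; iodine II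
Why: Stork–Zhao-type Wittig olefination with the α-iodo ylide made in the flask reacts through the kinetically favoured cis-oxaphosphetane and should give the (Z)-iodoalkene (iodine cis to C11), fast enough at −78 °C for the acetate to survive.

Step 22
Reactants: 30 (12Z)-iodoalkene; 31 potassium vinyltrifluoroborate
Product: 32 (12Z)-6α-acetoxy-7β,8α-bis(triethylsilyloxy)labda-12,14-diene
Conditions: PdCl2(dppf)·CH2Cl2 (5 mol %), Cs2CO3 (3 equiv), THF/H2O 10:1, 60 °C
Reagents that add atoms: 31 potassium vinyltrifluoroborate C=C[B-](F)(F)F.[K+]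
Why: Suzuki–Miyaura coupling of an alkenyl iodide with the vinyltrifluoroborate proceeds with retention of alkene geometry, so the vinyl group ends cis to C11 and the 12Z-diene is formed.

Step 23
Reactants: 32 (12Z)-6α-acetoxy-7β,8α-bis(triethylsilyloxy)labda-12,14-diene
Product: 33 (12Z)-6α-acetoxylabda-12,14-diene-7β,8α-diol (CNP0138393.1)
Conditions: HF·pyridine, pyridine, THF, 0 °C → rt
Reagents that add atoms: none
Why: Fluoride-driven cleavage of both triethylsilyl ethers under buffered, mildly acidic conditions avoids free alkoxides, so the acetyl group should stay on O6 and the acid-sensitive hydroxy diene is spared.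

Compound list
1 | (−)-α-santonin | C[C@H]1[C@@H]2CC[C@]3(C=CC(=O)C(=C3[C@H]2OC1=O)C)C | starting material
2 | sodium santoninate | [Na+].[O-]C(=O)[C@@H](C)[C@@H]1CC[C@@]2(C)C=CC(=O)C(C)=C2[C@H]1O | intermediate
3 | methyl santoninate, methyl (11S)-6α-hydroxy-3-oxoeudesma-1,4-dien-12-oate | COC(=O)[C@@H](C)[C@@H]1CC[C@@]2(C)C=CC(=O)C(C)=C2[C@H]1O | intermediate
4 | methyl (11S)-3,6-dioxoeudesma-1,4-dien-12-oate | COC(=O)[C@@H](C)[C@@H]1CC[C@@]2(C)C=CC(=O)C(C)=C2C1=O | intermediate
5 | potassium C6=C7 enolate of 4 | COC(=O)[C@@H](C)C1=C([O-])C2=C(C)C(=O)C=C[C@]2(C)CC1.[K+] | intermediate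
6 | methyl 7-hydroxy-3,6-dioxoeudesma-1,4-dien-12-oate | COC(=O)[C@@H](C)C1(O)CC[C@@]2(C)C=CC(=O)C(C)=C2C1=O | intermediate
7 | seco-santonin keto diester (key-step precursor) | COC(=O)C1=C(C)C(=O)C=C[C@]1(C)CCC(=O)C(C)C(=O)OC | intermediate
8 | dimethyl 3,7-dioxo-5β-drim-8-ene-11,19-dioate, cis-fused (key-step product) | COC(=O)C1=C(C)C(=O)C[C@@H]2C(C)(C(=O)OC)C(=O)CC[C@@]21C | intermediate
9 | dimethyl 3,7-dioxodrima-5,8-diene-11,19-dioate | COC(=O)C1=C(C)C(=O)C=C2C(C)(C(=O)OC)C(=O)CC[C@@]21C | intermediate
10 | potassium C2=C3 enolate of 9 | COC(=O)C1=C(C)C(=O)C=C2C(C)(C(=O)OC)C([O-])=CC[C@@]21C.[K+] | intermediate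
11 | dimethyl 7-oxo-3-(trifluoromethylsulfonyloxy)drima-2,5,8-triene-11,19-dioate | COC(=O)C1=C(C)C(=O)C=C2C(C)(C(=O)OC)C(OS(=O)(=O)C(F)(F)F)=CC[C@@]21C | intermediate
12 | dimethyl 7-oxodrima-2,5,8-triene-11,19-dioate | COC(=O)C1=C(C)C(=O)C=C2C(C)(C(=O)OC)C=CC[C@@]21C | intermediate
13 | dimethyl 7-oxodrima-5,8-diene-11,19-dioate | COC(=O)C1=C(C)C(=O)C=C2C(C)(C(=O)OC)CCC[C@@]21C | intermediate
14 | drima-5,8-diene-7,11,19-triol | OCC1=C(C)C(O)C=C2C(C)(CO)CCC[C@@]21C | intermediate
15 | 19-hydroxy-7-oxodrima-5,8-dien-11-al | O=CC1=C(C)C(=O)C=C2C(C)(CO)CCC[C@@]21C | intermediate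
16 | 19-hydroxy-7-oxodrim-5-en-11-al (9α-H) | O=C[C@H]1C(C)C(=O)C=C2C(C)(CO)CCC[C@@]21C | intermediate
17 | methyltriphenylphosphonium bromide | C[P+](c1ccccc1)(c1ccccc1)c1ccccc1.[Br-] | starting material
18 | 19-hydroxy-13,14,15,16-tetranorlabda-5,11-dien-7-one | C=C[C@H]1C(C)C(=O)C=C2C(C)(CO)CCC[C@@]21C | intermediate
19 | 19-tosyloxy-13,14,15,16-tetranorlabda-5,11-dien-7-one | C=C[C@H]1C(C)C(=O)C=C2C(C)(COS(=O)(=O)c3ccc(C)cc3)CCC[C@@]21C | intermediate
20 | potassium C7=C8 dienolate of 19 | C=C[C@H]1C(C)=C([O-])C=C2C(C)(COS(=O)(=O)c3ccc(C)cc3)CCC[C@@]21C.[K+] | intermediate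
21 | 8α-hydroxy-19-tosyloxy-13,14,15,16-tetranorlabda-5,11-dien-7-one | C=C[C@H]1[C@](C)(O)C(=O)C=C2C(C)(COS(=O)(=O)c3ccc(C)cc3)CCC[C@@]21C | intermediate
22 | 19-tosyloxy-13,14,15,16-tetranorlabda-5,11-diene-7β,8α-diol | C=C[C@H]1[C@](C)(O)[C@@H](O)C=C2C(C)(COS(=O)(=O)c3ccc(C)cc3)CCC[C@@]21C | intermediate
23 | 13,14,15,16-tetranorlabda-5,11-diene-7β,8α-diol | C=C[C@H]1[C@](C)(O)[C@@H](O)C=C2C(C)(C)CCC[C@@]21C | intermediate
24 | 7β,8α-bis(triethylsilyloxy)-13,14,15,16-tetranorlabda-5,11-diene | C=C[C@H]1[C@](C)(O[Si](CC)(CC)CC)[C@@H](O[Si](CC)(CC)CC)C=C2C(C)(C)CCC[C@@]21C | intermediate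
25 | 6α,12-diboryl adduct of 24 (5α-H) | BCC[C@H]1[C@](C)(O[Si](CC)(CC)CC)[C@@H](O[Si](CC)(CC)CC)[C@H](B)[C@H]2C(C)(C)CCC[C@@]21C | intermediate
26 | 7β,8α-bis(triethylsilyloxy)-13,14,15,16-tetranorlabdane-6α,12-diol | OCC[C@H]1[C@](C)(O[Si](CC)(CC)CC)[C@@H](O[Si](CC)(CC)CC)[C@H](O)[C@H]2C(C)(C)CCC[C@@]21C | intermediate
27 | 6α-hydroxy-7β,8α-bis(triethylsilyloxy)-13,14,15,16-tetranorlabdan-12-al | O=CC[C@H]1[C@](C)(O[Si](CC)(CC)CC)[C@@H](O[Si](CC)(CC)CC)[C@H](O)[C@H]2C(C)(C)CCC[C@@]21C | intermediate
28 | 6α-acetoxy-7β,8α-bis(triethylsilyloxy)-13,14,15,16-tetranorlabdan-12-al | O=CC[C@H]1[C@](C)(O[Si](CC)(CC)CC)[C@@H](O[Si](CC)(CC)CC)[C@H](OC(C)=O)[C@H]2C(C)(C)CCC[C@@]21C | intermediate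
29 | ethyltriphenylphosphonium bromide | CC[P+](c1ccccc1)(c1ccccc1)c1ccccc1.[Br-] | starting material
30 | (12Z)-6α-acetoxy-13-iodo-7β,8α-bis(triethylsilyloxy)-14,15-dinorlabd-12-ene | I/C(C)=C\C[C@H]1[C@](C)(O[Si](CC)(CC)CC)[C@@H](O[Si](CC)(CC)CC)[C@H](OC(C)=O)[C@H]2C(C)(C)CCC[C@@]21C | intermediate
31 | potassium vinyltrifluoroborate | C=C[B-](F)(F)F.[K+] | starting material
32 | (12Z)-6α-acetoxy-7β,8α-bis(triethylsilyloxy)labda-12,14-diene | C=C/C(C)=C\C[C@H]1[C@](C)(O[Si](CC)(CC)CC)[C@@H](O[Si](CC)(CC)CC)[C@H](OC(C)=O)[C@H]2C(C)(C)CCC[C@@]21C | intermediate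
33 | (12Z)-6α-acetoxylabda-12,14-diene-7β,8α-diol (CNP0138393.1) | C=C/C(C)=C\C[C@H]1[C@](C)(O)[C@@H](O)[C@H](OC(C)=O)[C@H]2C(C)(C)CCC[C@@]21C | target

Total step count: 23. Longest linear sequence: 23 steps (1 → 33); 17, 29 and 31 are bought.

Steps most likely to fail

Step 5 (key step). The addition is reversible and builds a quaternary C4 between C3, C5 and the ester. The equilibrium may therefore stop short of full closure, or the ambident enolate may close through oxygen. The fallback makes the same bond irreversibly under Lewis-acid instead of base control. Setting out from 7, TBSOTf/Et3N (CH2Cl2, −78 °C) should give the β-silyloxy enoate F1. A catalytic amount of Tf2NH (CH2Cl2, −78 °C) should then trigger an intramolecular Mukaiyama–Michael addition in which the silyl group moves to the C7 oxygen. This gives the cis-fused silyl dienol ether F2, which cannot revert. Saegusa–Ito oxidation of F2 (Pd(OAc)2, MeCN) leads directly to 9, where the route is rejoined.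

Step 6. Hydride abstraction from the neopentyl-type C5–H may be too slow. Prolonged heating could then bring dehydrogenation next to the C3 ketone or retro-addition. The fallback removes the second ketone first, so that only one carbonyl can enolise. Setting out from 8:
- Luche reduction (NaBH4, CeCl3, MeOH) takes both ketones to the diol F3.
- MnO2 re-oxidises only the allylic C7 carbinol to the hydroxy enone F4.
- Burgess dehydration, for which only C2–H is available, gives the Δ2 alkene F5.
- Soft enolisation (TMSOTf, Et3N) gives the trimethylsilyl dienol ether F6.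
- Saegusa–Ito oxidation delivers 12, where the route is rejoined; steps 7 and 8 fall away.

Step 18. The Δ5 alkene lies between two quaternary carbons. Its hydroboration may remain incomplete while the vinyl group reacts, or facial selectivity may erode on heating. The fallback splits the two tasks and replaces hydroboration of Δ5 by epoxide chemistry. Setting out from 24:
- mCPBA (NaHCO3, CH2Cl2) should epoxidise the more nucleophilic trisubstituted alkene from the open α face to the 5α,6α-epoxide F7.
- Cp2TiCl (from Cp2TiCl2/Mn, collidine·HCl) with 1,4-cyclohexadiene opens it by homolysis of the C5–O bond. The tertiary C5 radical takes up hydrogen from the α face to give the 6α-alcohol F8.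
- 9-BBN, then NaOH/H2O2, converts the vinyl group and gives 26, where the route is rejoined.

Further compounds
F1 | step 5 | tert-butyldimethylsilyl enol ether of 7 (β-silyloxy enoate) | COC(=O)C1=C(C)C(=O)C=C[C@]1(C)CCC(O[Si](C)(C)C(C)(C)C)=C(C)C(=O)OC
F2 | step 5 | C7 tert-butyldimethylsilyl dienol ether of 8 (cis-fused) | COC(=O)C1=C(C)C(O[Si](C)(C)C(C)(C)C)=C[C@@H]2C(C)(C(=O)OC)C(=O)CC[C@@]21C
F3 | step 6 | dimethyl 3,7-dihydroxy-5β-drim-8-ene-11,19-dioate | COC(=O)C1=C(C)C(O)C[C@@H]2C(C)(C(=O)OC)C(O)CC[C@@]21C
F4 | step 6 | dimethyl 3-hydroxy-7-oxo-5β-drim-8-ene-11,19-dioate | COC(=O)C1=C(C)C(=O)C[C@@H]2C(C)(C(=O)OC)C(O)CC[C@@]21C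
F5 | step 6 | dimethyl 7-oxo-5β-drima-2,8-diene-11,19-dioate | COC(=O)C1=C(C)C(=O)C[C@@H]2C(C)(C(=O)OC)C=CC[C@@]21C
F6 | step 6 | C7 trimethylsilyl dienol ether of F5 | COC(=O)C1=C(C)C(O[Si](C)(C)C)=C[C@@H]2C(C)(C(=O)OC)C=CC[C@@]21C
F7 | step 18 | 5α,6α-epoxy-7β,8α-bis(triethylsilyloxy)-13,14,15,16-tetranorlabd-11-ene | C=C[C@H]1[C@](C)(O[Si](CC)(CC)CC)[C@@H](O[Si](CC)(CC)CC)[C@@H]3O[C@@]32C(C)(C)CCC[C@@]21C
F8 | step 18 | 7β,8α-bis(triethylsilyloxy)-13,14,15,16-tetranorlabd-11-en-6α-ol (5α-H) | C=C[C@H]1[C@](C)(O[Si](CC)(CC)CC)[C@@H](O[Si](CC)(CC)CC)[C@H](O)[C@H]2C(C)(C)CCC[C@@]21C
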